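All runs were generated by integration for an exercise.

We want the share of its Xa that the north run has turned into Xp by 7.6 h.

- Xp in the north run at 7.6 h, as a share of the Xa charged

| flask | Xa | Xb | Xc | time |
|---|---|---|---|---|
| north-east | 0.200 M | 0.600 M | 0.00600 M |  |
| east | 0.120 M | 0.520 M | 0.00600 M |  |
| west | 0.200 M | 0.600 M | 0.0120 M |  |
| north | 0.0400 M | 0.600 M | 0.00600 M | 7.6 h |

| run | time / h | [Xp] / M |
|---|---|---|
| north-east run | 0.95 | 0.034 |
| north-east run | 1.9 | 0.039 |
| north-east run | 2.9 | 0.039 |
| north-east run | 3.8 | 0.043 |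
| north-east run | 4.8 | 0.043 |
| north-east run | 5.7 | 0.043 |
| north-east run | 6.7 | 0.043 |
| north-east run | 7.6 | 0.044 |
| east run | 0.95 | 0.021 |
| east run | 1.9 | 0.023 |
| east run | 2.9 | 0.022 |
| east run | 3.8 | 0.030 |
| east run | 4.8 | 0.027 |
| east run | 5.7 | 0.028 |
| east run | 6.7 | 0.026 |
| east run | 7.6 | 0.032 |
| west run | 0.95 | 0.086 |
| west run | 1.9 | 0.100 |
| west run | 2.9 | 0.098 |
| west run | 3.8 | 0.103 |
| west run | 4.8 | 0.102 |
| west run | 5.7 | 0.108 |
| west run | 6.7 | 0.102 |
| west run | 7.6 | 0.098 |

(readings scatter by 0.003 M)

- Overall: Xa + Xb -> Xp, with Xc as catalyst.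
- Constant volume, constant temperature.

The readings level off, so we take the mean of the last 4 readings of each run as its plateau: 0.0432 M in north-east, 0.0283 M in east and 0.103 M in west. On the north-east plateau 0.244 is the dose Φ, the natural logarithm of Xa charged over Xa left. The same measure reads 0.268 in east and 0.718 in west.

Take Xc first. By hand, a rate in step with Xc would give the west run twice the north-east dose, but the reading is 2.94 times it. The north run has the Xc of north-east, so this setting drops out.

Now Xa. If the rate is first order in Xa (pseudo-first-order) and Xa changes nothing else, Φ stays the same when less Xa is charged, and the share turned stays with it. Yet the east run reads higher than north-east, by 0.0240, against a scatter of 0.0163 on its Φ. That is a lean in the readings, not a firm trend.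

Xb cannot be separated from this in the east run, because east lowers Xb and Xa by the same 0.0800 M, whereas the north run keeps the Xb of north-east. We set Xb aside and continue the lean, since Xa falls by that same step again from east to north:

Φ(north) ≈ Φ(east) + (Φ(east) − Φ(north-east)) = 0.293

share = 1 − exp(−Φ) = 25.4 %

The forecast stands higher than our reckoning, at 36 %, with the words “This fits a poison that scales with Xa”.

The north run gives 26.6 % at 7.6 h, which is a Φ of 0.309, above the north-east plateau reading of 0.244.

    2 Xc ⇌ Xc2, settled at all times (809.0 M⁻¹)
    Xc2 + Xa + Xb → Xp + Xc2 (1843 M⁻² h⁻¹)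
    2 Xb → Q (13.61 M⁻¹ h⁻¹)
    Xc + J → E

By 2 Xb → Q alone, the Xb of the north run has a first half-life of 0.0612 h. In the east run, turning a quarter of the Xa takes a Φ of 0.288, above that run's plateau reading of 0.268, and the east run comes to it at 13.5 h.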